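Zeylenone hides a mirror plane through C1 and C4 of its cyclohexane ring: C2 and C6 are both oxygenated, and the C3 benzoate and the C4=C5 alkene are what one opened and one eliminated oxirane leave behind. The target is therefore cut back to an achiral meso 2,3:5,6-bis-epoxide carrying the C1 hydroxyl and the C1 benzoyloxymethyl group, built from Birch-reduced benzoic acid by enolate hydroxylation and hydroxyl-directed double epoxidation. A chiral (salen)cobalt benzoate then opens one of the two enantiotopic oxiranes at C3 with benzoic acid, installing the C3 ester of the target and fixing C1, C2 and C3 in a single operation. The surviving oxirane is later converted into the enone.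

Key step: step 7

Convention: ring carbons keep the zeylenone numbering in all names (C1 quaternary carbinol carbon, C2 carbinol carbon, C3 benzoyloxy carbon, C6 carbonyl carbon); α is the face of the C1 oxygen, β the face of the C1 CH2O group.
Assumption: the (salen)cobalt catalyst is taken to show the same sense of induction on the bis-epoxide as on cyclohexene oxide. The antipode that converts cyclohexene oxide and benzoic acid into (1R,2R)-2-(benzoyloxy)cyclohexanol is therefore used; the sense is to be confirmed on the final product, and the other commercial antipode is substituted if needed.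

Step 1
Reactants: 1 benzoic acid
Product: 3 cyclohexa-2,5-diene-1-carboxylic acid, via sodium cyclohexa-2,5-diene-1-carboxylate 2 (not isolated)
Conditions: Na, NH3(l), EtOH, −78 → −33 °C; NH4Cl; then aq HCl, 0 °C
Reagents that add atoms: none
Why: Birch reduction of the benzoate anion, in which the carbanion is protonated at C4 and then at C1 (the central carbon of the dienyl anion), should give the unconjugated 1,4-dihydro acid without forming a stereocentre.

Step 2
Reactants: 3 cyclohexa-2,5-diene-1-carboxylic acid
Product: 4 methyl cyclohexa-2,5-diene-1-carboxylate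
Conditions: TMSCHN2 (hexanes), MeOH–toluene (1:4), 0 °C → rt
Reagents that add atoms: trimethylsilyldiazomethane, C[Si](C)(C)C=[N+]=[N-]
Why: Diazoalkane esterification is an O-alkylation of the carboxylate under neutral conditions, so the doubly allylic C1–H never meets base and the diene should neither conjugate nor aromatise.

Step 3
Reactants: 4 methyl cyclohexa-2,5-diene-1-carboxylate
Product: 6 methyl 1-hydroxycyclohexa-2,5-diene-1-carboxylate, via potassium ester enolate 5 (not isolated)
Conditions: KHMDS, THF (degassed, Ar), −78 °C; then 3-phenyl-2-(phenylsulfonyl)oxaziridine, −78 °C; sat. aq NH4Cl at −78 °C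
Reagents that add atoms: 3-phenyl-2-(phenylsulfonyl)oxaziridine, O=S(=O)(N1OC1c1ccccc1)c1ccccc1
Why: Davis oxidation, in which the cross-conjugated dienolate (the species that is C1-alkylated in Birch reductive alkylations) attacks the oxaziridine oxygen through its α-carbon, should hydroxylate C1, the potassium counter-ion and low temperature suppressing addition to the sulfonimine by-product and the symmetric ring leaving C1 non-stereogenic.

Step 4
Reactants: 6 methyl 1-hydroxycyclohexa-2,5-diene-1-carboxylate
Product: 8 meso methyl 2α,3α:5α,6α-diepoxy-1α-hydroxycyclohexane-1β-carboxylate (both oxiranes cis to the C1 hydroxyl), via racemic mono-epoxide 7 (not isolated)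
Conditions: mCPBA (3.5 equiv), NaHCO3, CH2Cl2, 0 °C → rt, dark
Reagents that add atoms: 3-chloroperoxybenzoic acid, O=C(OO)c1cccc(Cl)c1
Why: Henbest-type hydroxyl-directed epoxidation, reinforced by the bulkier ester shielding the β-face, should deliver both oxygens to the α-face and so set all four oxirane carbons cis to the C1 oxygen, while the bicarbonate buffer and the electron-withdrawing ester hold back acid-triggered dehydration to methyl benzoate.

Step 5
Reactants: 8 meso bis-epoxy hydroxy ester
Product: 9 meso 2α,3α:5α,6α-diepoxy-1β-(hydroxymethyl)cyclohexan-1α-ol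
Conditions: NaBH4, MeOH, 0 °C, short reaction time; acetone, then sat. aq NH4Cl
Reagents that add atoms: none
Why: Borohydride reduction of an α-hydroxy ester (activated by the neighbouring hydroxyl) runs at 0 °C where oxiranes are inert, Payne rearrangement is impossible because the C1 hydroxyl is syn to both oxiranes, and the cold neutral quench limits transannular attack of the new primary alkoxide on C3 or C5, so all stereocentres should be untouched.

Step 6
Reactants: 9 meso bis-epoxy diol; 10 benzoyl chloride
Product: 11 meso (2α,3α:5α,6α-diepoxy-1α-hydroxycyclohexan-1β-yl)methyl benzoate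
Conditions: 10 (1.05 equiv), pyridine, CH2Cl2, −20 → 0 °C
Reagents that add atoms: benzoyl chloride, O=C(Cl)c1ccccc1
Why: Acylation in pyridine at low temperature should distinguish the primary hydroxyl from the tertiary one flanked by two oxiranes, and capping this oxygen also removes the only internal nucleophile able to reach an oxirane from the β-face.

Step 7
Reactants: 11 meso bis-epoxide primary benzoate; 1 benzoic acid
Product: 12 [(1S,2S,3R,5R,6R)-3-(benzoyloxy)-5,6-epoxy-1,2-dihydroxycyclohexyl]methyl benzoate (1α,2α-diol; 3β-benzoate; 5α,6α-oxirane)
Conditions: 1 (1.0–1.05 equiv), N,N′-bis(3,5-di-tert-butylsalicylidene)-trans-1,2-cyclohexanediamine cobalt(II) (single antipode, 5 mol %, oxidised in air to the Co(III) benzoate), i-Pr2NEt (1.0 equiv), TBME, 0 °C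
Reagents that add atoms: benzoic acid, O=C(O)c1ccccc1
Why: Proposed new method: one (salen)Co(III) centre binds an oxirane oxygen as a Lewis acid while a second delivers its benzoate ligand to the β-face of C3 in an intermolecular SN2 opening, and proton transfer from benzoic acid regenerates the cobalt benzoate. The closest known reaction type is the (salen)Co-catalysed enantioselective addition of benzoic acid to meso cyclohexene-oxide-type epoxides (and the related chiral phosphoric acid carboxylysis); new here is that the catalyst must choose between two enantiotopic oxiranes of a bis-epoxide with a free tertiary hydroxyl, not between the two carbons of one oxirane. No ring is closed; one oxirane opens and releases the C2 hydroxyl. The benzoate enters C3 with inversion and is therefore trans to the C2 oxygen, whose cis relation to the C1 hydroxyl was set in step 4, and the absolute configuration at C1, C2 and C3 comes from the catalyst alone. The step needs regioselectivity (C3 and C5 over C2 and C6), which the quaternary, oxygenated C1 should provide by shielding and inductively deactivating its neighbours, and enantiotopic-group selectivity (C3 over C5), for which catalyst and substrate preferences coincide only at C3 because in the mirror-image oxirane the catalyst-preferred carbon is the blocked C6. The minor mono-adduct keeps the oxirane matched to the catalyst and should be drained by a second opening to an achiral bis-benzoate, which should raise the enantiomeric purity of 12, while the amine-buffered medium is too mild for participation of the benzoate carbonyls.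

Step 8
Reactants: 12 epoxy diol dibenzoate
Product: 13 1α,2α-O-isopropylidene derivative of 12 (cis-fused dioxolane; oxirane and both benzoates retained)
Conditions: 2-methoxypropene, PPTS (cat.), CH2Cl2, 0 °C → rt; Et3N
Reagents that add atoms: 2-methoxypropene, C=C(C)OC
Why: Acid-catalysed ketalisation with the enol ether closes the five-membered dioxolane across the cis C1/C2 diol under conditions too weak to open the oxirane, and masking the C2 hydroxyl blocks 3→2 benzoyl migration in the next, mildly basic step without touching any stereocentre.

Step 9
Reactants: 13 epoxy acetonide dibenzoate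
Product: 14 [3β-(benzoyloxy)-6α-hydroxy-1α,2α-(isopropylidenedioxy)-5β-(phenylselanyl)cyclohexan-1β-yl]methyl benzoate
Conditions: (PhSe)2, NaBH4, EtOH–THF, 0 °C → rt
Reagents that add atoms: diphenyl diselenide, c1ccc(cc1)[Se][Se]c1ccccc1
Why: Opening of the oxirane by the phenylselenide–borate complex is an SN2 reaction that should occur at C5 from the β-face with inversion (SePh trans to the C6 hydroxyl), because C6 is neopentyl-like and deactivated by the C1 oxygen, as in cis-3-alkoxycyclohexene oxides that open at the distal carbon, and the weakly basic reagent should spare benzoates and ketal.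

Step 10
Reactants: 14 hydroxy selenide
Product: 16 [3β-(benzoyloxy)-6α-hydroxy-1α,2α-(isopropylidenedioxy)cyclohex-4-en-1β-yl]methyl benzoate, via selenoxide 15 (not isolated)
Conditions: mCPBA (1.05 equiv), CH2Cl2, −78 °C; then i-Pr2NH, −78 °C → rt
Reagents that add atoms: none
Why: Selenide oxidation followed by selenoxide syn elimination should take the syn hydrogen of C4, not the carbinol C6–H (the established bias of β-hydroxy selenoxides), giving the C4=C5 allylic alcohol and erasing the transient C5 stereocentre.

Step 11
Reactants: 16 allylic alcohol
Product: 17 zeylenone 1,2-acetonide, [3β-(benzoyloxy)-1α,2α-(isopropylidenedioxy)-6-oxocyclohex-4-en-1β-yl]methyl benzoate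
Conditions: Dess–Martin periodinane, NaHCO3, CH2Cl2, 0 °C → rt
Reagents that add atoms: none
Why: Dess–Martin oxidation converts the secondary allylic alcohol into the enone under buffered, base-free conditions, so the γ-benzoyloxy enone should neither eliminate benzoate nor epimerise, and the transient C6 stereocentre is removed on purpose.

Step 12
Reactants: 17 zeylenone 1,2-acetonide
Product: 18 zeylenone, [(1S,2S,3R)-3-(benzoyloxy)-1,2-dihydroxy-6-oxocyclohex-4-en-1-yl]methyl benzoate
Conditions: TFA–H2O (9:1), 0 °C → rt
Reagents that add atoms: none
Why: Acid-catalysed hydrolysis of the isopropylidene ketal should release the cis C1/C2 diol, benzoates and enone being stable to cold aqueous trifluoroacetic acid, with no stereocentre affected.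

Compound list
1 | benzoic acid | O=C(O)c1ccccc1 | starting material
2 | sodium cyclohexa-2,5-diene-1-carboxylate | [Na+].[O-]C(=O)C1C=CCC=C1 | intermediate (not isolated)
3 | cyclohexa-2,5-diene-1-carboxylic acid | O=C(O)C1C=CCC=C1 | intermediate
4 | methyl cyclohexa-2,5-diene-1-carboxylate | COC(=O)C1C=CCC=C1 | intermediate
5 | potassium enolate of 4 (potassium 1-methoxy-1-(cyclohexa-2,5-dien-1-ylidene)methanolate) | [K+].[O-]C(OC)=C1C=CCC=C1 | intermediate (not isolated)
6 | methyl 1-hydroxycyclohexa-2,5-diene-1-carboxylate (achiral) | COC(=O)C1(O)C=CCC=C1 | intermediate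
7 | methyl 2α,3α-epoxy-1α-hydroxycyclohex-5-ene-1β-carboxylate (racemic, one enantiomer drawn) | COC(=O)[C@@]1(O)[C@@H]2O[C@@H]2CC=C1 | intermediate (not isolated)
8 | meso methyl 2α,3α:5α,6α-diepoxy-1α-hydroxycyclohexane-1β-carboxylate | COC(=O)[C@@]1(O)[C@@H]2O[C@@H]2C[C@@H]3O[C@H]13 | intermediate
9 | meso 2α,3α:5α,6α-diepoxy-1β-(hydroxymethyl)cyclohexan-1α-ol | OC[C@@]1(O)[C@@H]2O[C@@H]2C[C@@H]3O[C@H]13 | intermediate
10 | benzoyl chloride | O=C(Cl)c1ccccc1 | starting material
11 | meso (2α,3α:5α,6α-diepoxy-1α-hydroxycyclohexan-1β-yl)methyl benzoate | O=C(c1ccccc1)OC[C@@]1(O)[C@@H]2O[C@@H]2C[C@@H]3O[C@H]13 | intermediate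
12 | [(1S,2S,3R,5R,6R)-3-(benzoyloxy)-5,6-epoxy-1,2-dihydroxycyclohexyl]methyl benzoate | O=C(c1ccccc1)OC[C@@]1(O)[C@@H]2O[C@@H]2C[C@@H](OC(=O)c2ccccc2)[C@@H]1O | intermediate
13 | 1α,2α-O-isopropylidene derivative of 12 | O=C(c1ccccc1)OC[C@@]12[C@@H]3O[C@@H]3C[C@@H](OC(=O)c3ccccc3)[C@@H]1OC(C)(C)O2 | intermediate
14 | [3β-(benzoyloxy)-6α-hydroxy-1α,2α-(isopropylidenedioxy)-5β-(phenylselanyl)cyclohexan-1β-yl]methyl benzoate | O=C(c1ccccc1)OC[C@@]12[C@H](O)[C@@H]([Se]c3ccccc3)C[C@@H](OC(=O)c3ccccc3)[C@@H]1OC(C)(C)O2 | intermediate
15 | selenoxide of 14 (configuration at selenium not defined) | O=C(c1ccccc1)OC[C@@]12[C@H](O)[C@@H]([Se](=O)c3ccccc3)C[C@@H](OC(=O)c3ccccc3)[C@@H]1OC(C)(C)O2 | intermediate (not isolated)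
16 | [3β-(benzoyloxy)-6α-hydroxy-1α,2α-(isopropylidenedioxy)cyclohex-4-en-1β-yl]methyl benzoate | O=C(c1ccccc1)OC[C@@]12[C@H](O)C=C[C@@H](OC(=O)c3ccccc3)[C@@H]1OC(C)(C)O2 | intermediate
17 | zeylenone 1,2-acetonide | O=C(c1ccccc1)OC[C@@]12C(=O)C=C[C@@H](OC(=O)c3ccccc3)[C@@H]1OC(C)(C)O2 | intermediate
18 | zeylenone, [(1S,2S,3R)-3-(benzoyloxy)-1,2-dihydroxy-6-oxocyclohex-4-en-1-yl]methyl benzoate (C1-OH cis to C2-OH, trans to C3-OBz) | O=C(OC[C@@]1(O)C(=O)C=C[C@@H](OC(=O)c2ccccc2)[C@@H]1O)c1ccccc1 | target

Total steps: 12. Longest linear sequence: 12 steps (1 → 18); benzoyl chloride 10 is bought.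

Steps most likely to fail

Step 7 (Proposed new method). What may go wrong: the catalyst may discriminate poorly between the two enantiotopic oxiranes, or turnover may stall because the free C1 hydroxyl or the product diol binds cobalt. Fallback with known chemistry: setting out from 11, the opening is run without asymmetric induction as a hydroxyl-directed titanium-mediated addition of benzoic acid (Ti(OiPr)4, 1, CH2Cl2, rt). This is the established C3-selective opening of 2,3-epoxy alcohols, here steered by the syn C1 alkoxide. It should give 12 as a racemate, that is together with the mirror-image epoxy diol dibenzoate F1. The enantiomers are then separated by preparative chromatography on a chiral stationary phase, and the route is rejoined at 12.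

Step 9. What may go wrong: loss of regiocontrol, with selenide attacking C6 through the trans-diaxial pathway that keeps the C1 and C3 substituents equatorial, instead of C5. Fallback: setting out from 13, the opening is run as before and the unseparated mixture of 14 and the regioisomeric hydroxy selenide F2 (6β-SePh, 5α-OH) is treated with MsCl/Et3N. This stereospecific anti elimination of β-hydroxy selenides should funnel both isomers into the single C5=C6 cyclohexene F3. Dye-sensitised photo-oxygenation (O2, tetraphenylporphyrin, hν, CH2Cl2) in the presence of Ac2O, pyridine and DMAP then performs a Schenck ene reaction. Because C1 is quaternary, only a C4 hydrogen can be taken, so oxygen must arrive at C6 with shift of the alkene to C4=C5. The allylic hydroperoxide F4 is dehydrated in the same flask to the enone, and the route is rejoined at 17, by-passing 15 and 16.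

Step 4. What may go wrong: incomplete facial control in the second epoxidation, or slow oxidation of the ester-deactivated alkenes that leaves time for acid-induced dehydration and aromatisation. Fallback: setting out from 6, the ester is reduced first (NaBH4, MeOH, 0 °C) to the diene diol F5, whose primary hydroxyl is benzoylated (10, pyridine, CH2Cl2, −20 °C) to the dienol benzoate F6. Hydroxyl-directed double epoxidation of F6 (mCPBA in two-phase CH2Cl2/aq NaHCO3) then acts on more electron-rich alkenes with a hydroxyl that is no longer hydrogen-bonded to an ester carbonyl, and should give 11 directly. The route is rejoined at 11, by-passing 8 and 9 and with them the free primary alkoxide next to the oxiranes.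

Further compounds
F1 | step 7 | enantiomer of 12, [(1R,2R,3S,5S,6S)-3-(benzoyloxy)-5,6-epoxy-1,2-dihydroxycyclohexyl]methyl benzoate | O=C(c1ccccc1)OC[C@]1(O)[C@H]2O[C@H]2C[C@H](OC(=O)c2ccccc2)[C@H]1O
F2 | step 9 | regioisomeric hydroxy selenide, [3β-(benzoyloxy)-5α-hydroxy-1α,2α-(isopropylidenedioxy)-6β-(phenylselanyl)cyclohexan-1β-yl]methyl benzoate | O=C(c1ccccc1)OC[C@@]12[C@@H]([Se]c3ccccc3)[C@H](O)C[C@@H](OC(=O)c3ccccc3)[C@@H]1OC(C)(C)O2
F3 | step 9 | [3β-(benzoyloxy)-1α,2α-(isopropylidenedioxy)cyclohex-5-en-1β-yl]methyl benzoate | O=C(c1ccccc1)OC[C@@]12C=CC[C@@H](OC(=O)c3ccccc3)[C@@H]1OC(C)(C)O2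
F4 | step 9 | [3β-(benzoyloxy)-6-hydroperoxy-1α,2α-(isopropylidenedioxy)cyclohex-4-en-1β-yl]methyl benzoate (C6 configuration not defined, both epimers converge) | O=C(c1ccccc1)OC[C@@]12C(OO)C=C[C@@H](OC(=O)c3ccccc3)[C@@H]1OC(C)(C)O2
F5 | step 4 | 1-(hydroxymethyl)cyclohexa-2,5-dien-1-ol | OCC1(O)C=CCC=C1
F6 | step 4 | (1-hydroxycyclohexa-2,5-dien-1-yl)methyl benzoate | O=C(OCC1(O)C=CCC=C1)c1ccccc1
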